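**Retrosynthetic overview**

1. Target ⇐ 29 ⇐ 27 ⇐ α-ketol 25 ⇐ ten-membered 3,4-diol 24. The late steps are O5 angeloylation, release of the C13 methylene from a C11 Mannich base, and O8 desilylation.
2. Enabling feature: the C3(=O)–C4(OH)(CH3) tertiary α-ketol inside the ten-membered carbocycle, next to the C5 oxygen. This 1,2-dioxygenated ring bond is the retron of a reductive aldehyde–ketone (pinacol) coupling, so cutting C3–C4 opens the carbocycle to keto-aldehyde 23.
3. 23 ⇐ diene 22: one oxidative cleavage turns the prenyl terminus into the C3 aldehyde and the methallyl terminus into the C4 methyl ketone. 22 ⇐ lactone 21 ⇐ aldehyde 16 + alkoxyallylborane (C5–C6 bond, O5/O6 syn).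
4. 16 ⇐ Evans syn-aldol (C7–C8 bond) of succinate imide 11 with α-isobutyryloxy aldehyde 7. 7 comes from (R)-citronellal (C8–C10 and C1–C3) by proline α-oxygenation (C9).
5. Ring order: γ-lactone first (step 12, O6–C12), ten-membered carbocycle last by C3–C4 bond formation (step 15).

Key step: step 15

Remark on the chemistry: locants follow a germacranolide numbering (C3 ketone carbon, C4 tertiary carbinol, C5 O-angelate, C6 lactone O–CH, C7 ring fusion, C8 free OH, C9 O-isobutyrate, C10 CH(CH3), C11/C12/C13 lactone α-carbon, carbonyl and methylene); the C3 carbinol of 24 may have either configuration and is drawn undefined because step 16 oxidises it.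

**Route**

Step 1
Reactants: 1 (R)-citronellal
Product: 3 (2R,3R)-3,7-dimethyl-2-[(phenylamino)oxy]oct-6-en-1-ol, via aminoxy aldehyde 2 (not isolated)
Conditions: PhNO, L-proline (20 mol %), CHCl3, 4 °C; then NaBH4, EtOH, 0 °C
Reagents that add atoms: nitrosobenzene O=Nc1ccccc1
Why: Proline-enamine α-aminoxylation (O-nitroso aldol) in which L-proline directs the nitroso oxygen to one enamine face and so sets the C9 oxygen (2R) under catalyst control, while the in situ NaBH4 reduction removes the epimerisable aldehyde before work-up.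

Step 2
Reactants: 3 (2R,3R)-3,7-dimethyl-2-[(phenylamino)oxy]oct-6-en-1-ol
Product: 4 (2R,3R)-3,7-dimethyloct-6-ene-1,2-diol
Conditions: Zn dust, AcOH–EtOH, rt
Reagents that add atoms: none
Why: Reductive N–O bond cleavage by zinc in acetic acid should free the secondary hydroxyl without touching the trisubstituted alkene or either stereocentre.

Step 3
Reactants: 4 (2R,3R)-3,7-dimethyloct-6-ene-1,2-diol
Product: 6 (2R,3R)-1-hydroxy-3,7-dimethyloct-6-en-2-yl 2-methylpropanoate, via cyclic orthoester 5 (not isolated)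
Conditions: (MeO)3CCH(CH3)2, CSA (2 mol %), CH2Cl2, rt; then AcOH–H2O, 0 °C
Reagents that add atoms: trimethyl orthoisobutyrate COC(OC)(OC)C(C)C; water O
Why: Cyclic orthoester formation followed by kinetic acid hydrolysis of the 2-alkoxy-1,3-dioxolane is a known regioselective mono-acylation of terminal 1,2-diols that should leave the ester on the secondary oxygen and free the primary one, with no stereocentre touched.

Step 4
Reactants: 6 (2R,3R)-1-hydroxy-3,7-dimethyloct-6-en-2-yl 2-methylpropanoate
Product: 7 (2R,3R)-3,7-dimethyl-1-oxooct-6-en-2-yl 2-methylpropanoate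
Conditions: Dess–Martin periodinane, NaHCO3, CH2Cl2, 0 °C to rt; used crude
Reagents that add atoms: none
Why: Dess–Martin oxidation of the primary alcohol under buffered non-basic conditions should give the α-acyloxy aldehyde without epimerisation or acyl shift provided it is used at once.

Step 5
Reactants: 8 4-(tert-butoxy)-4-oxobutanoic acid and 9 (4R)-4-benzyl-1,3-oxazolidin-2-one
Product: 11 tert-butyl 4-[(4R)-4-benzyl-2-oxo-1,3-oxazolidin-3-yl]-4-oxobutanoate, via mixed pivalic anhydride 10 (not isolated)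
Conditions: 8, t-BuCOCl, Et3N, THF, −20 °C; then 9, LiCl, rt
Reagents that add atoms: none
Why: N-acylation of the oxazolidinone through the mixed pivalic anhydride with LiCl/Et3N activation is the standard imide synthesis and leaves the tert-butyl ester intact.

Step 6
Reactants: 11 tert-butyl 4-[(4R)-4-benzyl-2-oxo-1,3-oxazolidin-3-yl]-4-oxobutanoate and 7 (2R,3R)-3,7-dimethyl-1-oxooct-6-en-2-yl 2-methylpropanoate
Product: 13 tert-butyl (3R,4R,5R,6R)-3-{[(4R)-4-benzyl-2-oxo-1,3-oxazolidin-3-yl]carbonyl}-4-hydroxy-6,10-dimethyl-5-[(2-methylpropanoyl)oxy]undec-9-enoate, via boron enolate 12 (not isolated)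
Conditions: 11, n-Bu2BOTf, i-Pr2NEt, CH2Cl2, −78 to 0 °C; then 7, −78 to 0 °C; pH 7 buffer, MeOH, 30 % H2O2, 0 °C
Reagents that add atoms: none
Why: Evans syn-aldol reaction through the (Z)-boron enolate and a Zimmerman–Traxler chair in which the (R)-benzyl auxiliary chooses the enolate face, which should set C7 and C8 (2,3-syn, reagent control overriding the weak facial bias of the α-acyloxy aldehyde) with the C8 hydroxyl syn to the C9 oxygen.

Step 7
Reactants: 13 syn-aldol imide
Product: 14 tert-butyl (3R,4R,5R,6R)-3-{[(4R)-4-benzyl-2-oxo-1,3-oxazolidin-3-yl]carbonyl}-4-[(tert-butyldimethylsilyl)oxy]-6,10-dimethyl-5-[(2-methylpropanoyl)oxy]undec-9-enoate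
Conditions: TBSOTf, 2,6-lutidine, CH2Cl2, −78 to −40 °C
Reagents that add atoms: tert-butyldimethylsilyl triflate CC(C)(C)[Si](C)(C)OS(=O)(=O)C(F)(F)F
Why: Silyl triflate silylation of the hindered β-hydroxy imide protects O8 for the rest of the route and blocks both retro-aldol and lactonisation onto C12.

Step 8
Reactants: 14 O8-TBS aldol imide
Product: 15 tert-butyl (3R,4R,5R,6R)-4-[(tert-butyldimethylsilyl)oxy]-3-[(ethylsulfanyl)carbonyl]-6,10-dimethyl-5-[(2-methylpropanoyl)oxy]undec-9-enoate
Conditions: EtSH, n-BuLi, THF, −78 to 0 °C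
Reagents that add atoms: ethanethiol CCS
Why: Lithium ethanethiolate displaces the oxazolidinone at the exocyclic imide carbonyl (thioester exchange), which is far more electrophilic than the isobutyrate and tert-butyl esters.

Step 9
Reactants: 15 S-ethyl thioester
Product: 16 tert-butyl (3R,4R,5R,6R)-4-[(tert-butyldimethylsilyl)oxy]-3-formyl-6,10-dimethyl-5-[(2-methylpropanoyl)oxy]undec-9-enoate
Conditions: Et3SiH, Pd/C (10 wt %), acetone, rt
Reagents that add atoms: none
Why: Fukuyama reduction (palladium-catalysed hydrosilane reduction of a thioester) stops at the aldehyde, leaves both esters, the silyl ether and the trisubstituted alkene untouched, and its neutral medium avoids epimerisation at C7.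

Step 10
Reactants: 17 2-methylprop-2-en-1-ol
Product: 18 3-(methoxymethoxy)-2-methylprop-1-ene
Conditions: MOMCl, i-Pr2NEt, CH2Cl2, 0 °C to rt
Reagents that add atoms: chloromethyl methyl ether COCCl
Why: O-alkylation of the allylic alcohol with MOMCl and a hindered amine base gives the allyl ether needed for metalation.

Step 11
Reactants: 16 C6 aldehyde and 18 3-(methoxymethoxy)-2-methylprop-1-ene
Product: 20 tert-butyl (3S,4R,5R,6R)-4-[(tert-butyldimethylsilyl)oxy]-3-[(1S,2S)-1-hydroxy-2-(methoxymethoxy)-3-methylbut-3-en-1-yl]-6,10-dimethyl-5-[(2-methylpropanoyl)oxy]undec-9-enoate, via allylborane 19 (not isolated)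
Conditions: 18, s-BuLi, THF, −78 °C; (+)-Ipc2BOMe; BF3·OEt2; then 16, −78 °C; pH 7 buffer, 30 % H2O2, 0 °C to rt
Reagents that add atoms: none
Why: Brown alkoxyallylboration, in which the lithiated ether gives the (Z)-γ-alkoxyallylborane that adds through a closed chair transition state so that the Z geometry makes O5 and O6 syn while the isopinocampheyl groups derived from (−)-α-pinene direct attack to the Re face of the aldehyde and so should fix C6 and C5 under reagent control.

Step 12
Reactants: 20 homoallylic alcohol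
Product: 21 (4S,5S)-4-{(1R,2R,3R)-1-[(tert-butyldimethylsilyl)oxy]-3,7-dimethyl-2-[(2-methylpropanoyl)oxy]oct-6-en-1-yl}-5-[(1S)-1-(methoxymethoxy)-2-methylprop-2-en-1-yl]oxolan-2-one
Conditions: p-TsOH·H2O (10 mol %), CH2Cl2, rt
Reagents that add atoms: none
Why: Acid-catalysed intramolecular transesterification (5-exo-trig lactonisation) by the only free hydroxyl, O6, closes the trans-disubstituted γ-lactone without changing any stereocentre.

Step 13
Reactants: 21 γ-lactone
Product: 22 (3R,4S,5S)-4-{(1R,2R,3R)-1-[(tert-butyldimethylsilyl)oxy]-3,7-dimethyl-2-[(2-methylpropanoyl)oxy]oct-6-en-1-yl}-3-[(dimethylamino)methyl]-5-[(1S)-1-(methoxymethoxy)-2-methylprop-2-en-1-yl]oxolan-2-one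
Conditions: LiN(SiMe3)2, THF, −78 °C; CH2=NMe2+ I−, −78 to 0 °C
Reagents that add atoms: N,N-dimethylmethyleneiminium iodide (Eschenmoser's salt) C=[N+](C)C.[I-]
Why: Kinetic enolisation of the lactone at its unhindered α-CH2 (faster than at the hindered isobutyrate methine) and Mannich alkylation anti to the C7 substituent installs C13 as a dimethylaminomethyl group, the standard masked form of an α-methylene lactone, and the new C11 centre is lost again in step 19.

Step 14
Reactants: 22 Mannich-base diene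
Product: 23 (3R,4S,5S)-4-{(1R,2R,3R)-1-[(tert-butyldimethylsilyl)oxy]-3-methyl-2-[(2-methylpropanoyl)oxy]-6-oxohexyl}-3-[(dimethylamino)methyl]-5-[(1R)-1-(methoxymethoxy)-2-oxopropyl]oxolan-2-one
Conditions: OsO4 (2 mol %), NaIO4, 2,6-lutidine, dioxane–H2O (3:1), rt
Reagents that add atoms: sodium periodate [Na+].[O-]I(=O)(=O)=O
Why: Lemieux–Johnson oxidative cleavage (OsO4 dihydroxylation then periodate glycol cleavage) of both electron-rich alkenes unveils the C3 aldehyde and the C4 methyl ketone in one operation while the 2,6-lutidine buffer keeps the α-alkoxy ketone from epimerising.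

Step 15
Reactants: 23 keto-aldehyde
Product: 24 ten-membered 3,4-diol (C3 secondary carbinol; C4 tertiary carbinol; O5 MOM; O8 TBS; O9 isobutyrate; C11 CH2NMe2)
Conditions: SmI2 (0.1 M in THF, 4 equiv), t-BuOH (2 equiv), THF, rt, 23 added over 10 h to 2 mM final concentration; then sat. aq. NH4Cl
Reagents that add atoms: none
Why: SmI2 reduces the unhindered aldehyde faster than the α-alkoxy ketone, and the trivalent-samarium ketyl at C3, which can also bind the ketone oxygen, adds to C4, after which a second electron and t-BuOH give the samarium diolate (intramolecular pinacol cross-coupling). The closest known reaction type is the samarium- or titanium-mediated pinacol macrocyclisation of keto-aldehydes and dialdehydes to eight- to fourteen-membered carbocycles under high dilution. The ten-membered carbocycle closes by 10-exo-trig addition of the C3 ketyl to the ketone C=O, helped by the trans-disubstituted lactone and the contiguous substituents that limit the rotamers of the tether, and the C–C bond formation is irreversible so ring strain cannot reverse it. C4 is expected to be set by 1,2-induction from C5: the C5–OMOM bond lies anti to the incoming C3 (polar Felkin–Anh) with the lactone carbon C6 gauche and inside, an arrangement the C7-linked tether can reach, so C3 should add to the face that places the 4-OH cis to the 5-oxygen on the ring as in the target; C3 is formed as a carbinol of either configuration and is erased in step 16. The step needs chemoselectivity for the two carbonyls over a conjugated lactone, over the α-alkoxy C–O bond and over intermolecular coupling: the enoate is absent because C13 is stored as the saturated Mannich base, HMPA is omitted so the α-OMOM and isobutyrate groups should not be cleaved, and slow addition to excess SmI2 at 2 mM suppresses dimers.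

Step 16
Reactants: 24 ten-membered 3,4-diol
Product: 25 ten-membered α-ketol (C3 ketone; C4 tertiary carbinol; O5 MOM; O8 TBS; C11 CH2NMe2)
Conditions: (COCl)2, DMSO, CH2Cl2, −78 °C; then Et3N, −78 to 0 °C
Reagents that add atoms: none
Why: Swern oxidation converts the secondary C3 carbinol of the secondary/tertiary 1,2-diol into the ketone without glycol cleavage (the tertiary C4 hydroxyl cannot be oxidised), which removes the stereocentre at C3 and gives the α-ketol.

Step 17
Reactants: 25 ten-membered α-ketol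
Product: 26 5-hydroxy α-ketol (free O5–H; O8 TBS; C11 CH2NMe2)
Conditions: Me2BBr, CH2Cl2, −78 °C; then THF–sat. aq. NaHCO3
Reagents that add atoms: none
Why: Bromodimethylborane cleaves the MOM acetal at −78 °C through the bromomethyl ether, which hydrolyses on work-up, and should leave the TBS ether, the esters and the α-ketol intact.

Step 18
Reactants: 26 5-hydroxy α-ketol
Product: 27 5-O-angelate (O8 TBS; C11 CH2NMe2)
Conditions: angelic acid, 2,4,6-Cl3C6H2COCl, Et3N, toluene, rt; then 26, toluene, 75 °C (no DMAP)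
Reagents that add atoms: angelic acid C/C=C(/C)C(=O)O
Why: Yamaguchi-type esterification with the preformed mixed anhydride acylates the only reactive hydroxyl (secondary O5, the tertiary O4 being inert), and the DMAP-free conditions are chosen to keep the (Z)-geometry of the angeloyl group.

Step 19
Reactants: 27 5-O-angelate
Product: 29 8-O-TBS ether of the target (α-methylene lactone restored), via ammonium iodide 28 (not isolated)
Conditions: MeI, MeCN, rt; evaporate; then sat. aq. NaHCO3–EtOAc, rt
Reagents that add atoms: none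
Why: Exhaustive N-methylation followed by Hofmann-type E1cB elimination of trimethylamine from the β-ammonium lactone under bicarbonate regenerates the α-methylene-γ-butyrolactone under conditions that should not touch the α-ketol or the esters.

Step 20
Reactants: 29 8-O-TBS ether of the target
Product: 30 target CNP0223049.1
Conditions: HF·pyridine, pyridine, THF, 0 °C to rt
Reagents that add atoms: none
Why: Fluoride-mediated desilylation with buffered HF·pyridine removes the last protecting group under mildly acidic conditions that should avoid acyl migration between O9 and O8 and retro-aldol of the ketol.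

**Compound list**

1 | (R)-citronellal, (3R)-3,7-dimethyloct-6-enal | O=CC[C@H](C)CCC=C(C)C | starting material
2 | (2R,3R)-3,7-dimethyl-2-[(phenylamino)oxy]oct-6-enal | O=C[C@H](ONc1ccccc1)[C@H](C)CCC=C(C)C | intermediate (not isolated)
3 | (2R,3R)-3,7-dimethyl-2-[(phenylamino)oxy]oct-6-en-1-ol | OC[C@H](ONc1ccccc1)[C@H](C)CCC=C(C)C | intermediate
4 | (2R,3R)-3,7-dimethyloct-6-ene-1,2-diol | OC[C@H](O)[C@H](C)CCC=C(C)C | intermediate
5 | (4R)-2-methoxy-4-[(2R)-6-methylhept-5-en-2-yl]-2-(propan-2-yl)-1,3-dioxolane (cyclic orthoester, both epimers at C2) | COC1(C(C)C)OC[C@@H]([C@H](C)CCC=C(C)C)O1 | intermediate (not isolated)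
6 | (2R,3R)-1-hydroxy-3,7-dimethyloct-6-en-2-yl 2-methylpropanoate | OC[C@H](OC(=O)C(C)C)[C@H](C)CCC=C(C)C | intermediate
7 | (2R,3R)-3,7-dimethyl-1-oxooct-6-en-2-yl 2-methylpropanoate | O=C[C@H](OC(=O)C(C)C)[C@H](C)CCC=C(C)C | intermediate
8 | 4-(tert-butoxy)-4-oxobutanoic acid (mono-tert-butyl succinate) | CC(C)(C)OC(=O)CCC(=O)O | starting material
9 | (4R)-4-benzyl-1,3-oxazolidin-2-one | O=C1N[C@H](Cc2ccccc2)CO1 | starting material
10 | 4-(tert-butoxy)-4-oxobutanoic 2,2-dimethylpropanoic anhydride | CC(C)(C)OC(=O)CCC(=O)OC(=O)C(C)(C)C | intermediate (not isolated)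
11 | tert-butyl 4-[(4R)-4-benzyl-2-oxo-1,3-oxazolidin-3-yl]-4-oxobutanoate | CC(C)(C)OC(=O)CCC(=O)N1[C@H](Cc2ccccc2)COC1=O | intermediate
12 | (Z)-di-n-butylboron enolate of imide 11 | CCCCB(CCCC)O/C(=C\CC(=O)OC(C)(C)C)N1[C@H](Cc2ccccc2)COC1=O | intermediate (not isolated)
13 | tert-butyl (3R,4R,5R,6R)-3-{[(4R)-4-benzyl-2-oxo-1,3-oxazolidin-3-yl]carbonyl}-4-hydroxy-6,10-dimethyl-5-[(2-methylpropanoyl)oxy]undec-9-enoate | CC(C)=CCC[C@@H](C)[C@@H](OC(=O)C(C)C)[C@H](O)[C@@H](CC(=O)OC(C)(C)C)C(=O)N1[C@H](Cc2ccccc2)COC1=O | intermediate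
14 | tert-butyl (3R,4R,5R,6R)-3-{[(4R)-4-benzyl-2-oxo-1,3-oxazolidin-3-yl]carbonyl}-4-[(tert-butyldimethylsilyl)oxy]-6,10-dimethyl-5-[(2-methylpropanoyl)oxy]undec-9-enoate | CC(C)=CCC[C@@H](C)[C@@H](OC(=O)C(C)C)[C@H](O[Si](C)(C)C(C)(C)C)[C@@H](CC(=O)OC(C)(C)C)C(=O)N1[C@H](Cc2ccccc2)COC1=O | intermediate
15 | tert-butyl (3R,4R,5R,6R)-4-[(tert-butyldimethylsilyl)oxy]-3-[(ethylsulfanyl)carbonyl]-6,10-dimethyl-5-[(2-methylpropanoyl)oxy]undec-9-enoate | CC(C)=CCC[C@@H](C)[C@@H](OC(=O)C(C)C)[C@H](O[Si](C)(C)C(C)(C)C)[C@@H](CC(=O)OC(C)(C)C)C(=O)SCC | intermediate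
16 | tert-butyl (3R,4R,5R,6R)-4-[(tert-butyldimethylsilyl)oxy]-3-formyl-6,10-dimethyl-5-[(2-methylpropanoyl)oxy]undec-9-enoate | CC(C)=CCC[C@@H](C)[C@@H](OC(=O)C(C)C)[C@H](O[Si](C)(C)C(C)(C)C)[C@@H](CC(=O)OC(C)(C)C)C=O | intermediate
17 | 2-methylprop-2-en-1-ol | C=C(C)CO | starting material
18 | 3-(methoxymethoxy)-2-methylprop-1-ene | C=C(C)COCOC | intermediate
19 | (Z)-[3-(methoxymethoxy)-2-methylprop-2-en-1-yl]diisopinocampheylborane (isopinocampheyl groups from (−)-α-pinene) | COCO/C=C(/C)CB([C@H]1C[C@H]2C[C@@H]([C@@H]1C)C2(C)C)[C@H]1C[C@H]2C[C@@H]([C@@H]1C)C2(C)C | intermediate (not isolated)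
20 | tert-butyl (3S,4R,5R,6R)-4-[(tert-butyldimethylsilyl)oxy]-3-[(1S,2S)-1-hydroxy-2-(methoxymethoxy)-3-methylbut-3-en-1-yl]-6,10-dimethyl-5-[(2-methylpropanoyl)oxy]undec-9-enoate | CC(C)=CCC[C@@H](C)[C@@H](OC(=O)C(C)C)[C@H](O[Si](C)(C)C(C)(C)C)[C@@H](CC(=O)OC(C)(C)C)[C@H](O)[C@@H](OCOC)C(C)=C | intermediate
21 | (4S,5S)-4-{(1R,2R,3R)-1-[(tert-butyldimethylsilyl)oxy]-3,7-dimethyl-2-[(2-methylpropanoyl)oxy]oct-6-en-1-yl}-5-[(1S)-1-(methoxymethoxy)-2-methylprop-2-en-1-yl]oxolan-2-one | CC(C)=CCC[C@@H](C)[C@@H](OC(=O)C(C)C)[C@H](O[Si](C)(C)C(C)(C)C)[C@H]1CC(=O)O[C@@H]1[C@@H](OCOC)C(C)=C | intermediate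
22 | (3R,4S,5S)-4-{(1R,2R,3R)-1-[(tert-butyldimethylsilyl)oxy]-3,7-dimethyl-2-[(2-methylpropanoyl)oxy]oct-6-en-1-yl}-3-[(dimethylamino)methyl]-5-[(1S)-1-(methoxymethoxy)-2-methylprop-2-en-1-yl]oxolan-2-one | CC(C)=CCC[C@@H](C)[C@@H](OC(=O)C(C)C)[C@H](O[Si](C)(C)C(C)(C)C)[C@H]1[C@H](CN(C)C)C(=O)O[C@@H]1[C@@H](OCOC)C(C)=C | intermediate
23 | (3R,4S,5S)-4-{(1R,2R,3R)-1-[(tert-butyldimethylsilyl)oxy]-3-methyl-2-[(2-methylpropanoyl)oxy]-6-oxohexyl}-3-[(dimethylamino)methyl]-5-[(1R)-1-(methoxymethoxy)-2-oxopropyl]oxolan-2-one | O=CCC[C@@H](C)[C@@H](OC(=O)C(C)C)[C@H](O[Si](C)(C)C(C)(C)C)[C@H]1[C@H](CN(C)C)C(=O)O[C@@H]1[C@@H](OCOC)C(C)=O | intermediate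
24 | ten-membered 3,4-diol fused to the γ-lactone: C3 CH(OH) of either configuration, C4 C(OH)CH3, C5 OMOM, C8 OTBS, C9 O-isobutyrate, C10 CH3, C11 CH2NMe2; C4–C11 configured as in the SMILES | CN(C)C[C@@H]1C(=O)O[C@H]2[C@H]1[C@@H](O[Si](C)(C)C(C)(C)C)[C@H](OC(=O)C(C)C)[C@H](C)CCC(O)[C@](C)(O)[C@@H]2OCOC | intermediate
25 | ten-membered α-ketol: as 24 but C3 ketone | CN(C)C[C@@H]1C(=O)O[C@H]2[C@H]1[C@@H](O[Si](C)(C)C(C)(C)C)[C@H](OC(=O)C(C)C)[C@H](C)CCC(=O)[C@](C)(O)[C@@H]2OCOC | intermediate
26 | 5-hydroxy α-ketol: as 25 but free O5–H | CN(C)C[C@@H]1C(=O)O[C@H]2[C@H]1[C@@H](O[Si](C)(C)C(C)(C)C)[C@H](OC(=O)C(C)C)[C@H](C)CCC(=O)[C@](C)(O)[C@@H]2O | intermediate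
27 | 5-O-angelate: as 26 but O5 (Z)-2-methylbut-2-enoate | CN(C)C[C@@H]1C(=O)O[C@H]2[C@H]1[C@@H](O[Si](C)(C)C(C)(C)C)[C@H](OC(=O)C(C)C)[C@H](C)CCC(=O)[C@](C)(O)[C@@H]2OC(=O)/C(C)=C\C | intermediate
28 | trimethylammonium iodide of 27 | C[N+](C)(C)C[C@@H]1C(=O)O[C@H]2[C@H]1[C@@H](O[Si](C)(C)C(C)(C)C)[C@H](OC(=O)C(C)C)[C@H](C)CCC(=O)[C@](C)(O)[C@@H]2OC(=O)/C(C)=C\C.[I-] | intermediate (not isolated)
29 | 8-O-TBS ether of the target (α-methylene lactone) | C=C1C(=O)O[C@H]2[C@H]1[C@@H](O[Si](C)(C)C(C)(C)C)[C@H](OC(=O)C(C)C)[C@H](C)CCC(=O)[C@](C)(O)[C@@H]2OC(=O)/C(C)=C\C | intermediate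
30 | CNP0223049.1 | C=C1C(=O)O[C@H]2[C@H]1[C@@H](O)[C@H](OC(=O)C(C)C)[C@H](C)CCC(=O)[C@](C)(O)[C@@H]2OC(=O)/C(C)=C\C | target

**Summary**

Total step count: 20.
Longest linear sequence: 18 steps (steps 1–4, 6–9 and 11–20, from (R)-citronellal).

Three steps most likely to fail:

Step 15. Intermolecular pinacol coupling or plain reduction of the aldehyde may outrun the slow ten-membered closure, or C3 may add to the wrong face of the ketone. The fallback sets out from diene 22 and closes the ring by ring-closing metathesis between the prenyl-type and the methallyl-type alkene instead. Conditions would be 22 as its camphorsulfonate salt, second-generation Hoveyda–Grubbs catalyst, toluene, 80 °C, 1 mM. This should give the macrocyclic C3=C4 alkene F1. Dihydroxylation of F1 from its exposed peripheral face (OsO4 cat., N-methylmorpholine N-oxide, acetone–water) then gives the 3,4-diol and comes back to the route at 24.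

Step 11. The hindered α-branched aldehyde may react sluggishly with the β-methyl-substituted alkoxyallylborane, or mismatched double diastereoselection may erode control at C5/C6. The fallback sets out from aldehyde 16 with a primary-amine-catalysed syn-aldol reaction with hydroxyacetone (O-tert-butyl-L-threonine, NMP, 4 °C), which would give the syn-diol methyl ketone F2. Acid lactonisation (p-TsOH, CH2Cl2) gives the hydroxy ketone lactone F3, and MOM protection (MOMCl, i-Pr2NEt) gives the MOM ether ketone F4. Wittig methylenation of the ketone (Ph3PCH3Br, KN(SiMe3)2, THF, −78 to 0 °C) comes back to the route at 21.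

Step 18. Z-to-E isomerisation of the angeloyl unit to the tigloyl ester may occur during acyl transfer, or acylation of the hindered carbinol may fail. The fallback sets out from 26 by esterification with 2-(diphenoxyphosphoryl)propanoic acid (DCC, DMAP cat., CH2Cl2) to give the phosphonate ester F5. A Z-selective Ando-type Horner–Wadsworth–Emmons reaction with acetaldehyde (NaI, DBU, THF, −78 to 0 °C) then builds the (Z)-2-methylbut-2-enoate in place and comes back to the route at 27.

Further compounds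
F1 | step 15 | macrocyclic C3=C4 alkene (ten-membered trisubstituted cycloalkene of either geometry; O5 MOM; O8 TBS; C11 CH2NMe2) | CN(C)C[C@@H]1C(=O)O[C@H]2[C@H]1[C@@H](O[Si](C)(C)C(C)(C)C)[C@H](OC(=O)C(C)C)[C@H](C)CCC=C(C)[C@@H]2OCOC
F2 | step 11 | syn-diol methyl ketone (tert-butyl ester; C5–OH and C6–OH syn; C4 ketone) | CC(C)=CCC[C@@H](C)[C@@H](OC(=O)C(C)C)[C@H](O[Si](C)(C)C(C)(C)C)[C@@H](CC(=O)OC(C)(C)C)[C@H](O)[C@@H](O)C(C)=O
F3 | step 11 | hydroxy ketone lactone (γ-lactone on O6; free C5–OH; C4 ketone) | CC(C)=CCC[C@@H](C)[C@@H](OC(=O)C(C)C)[C@H](O[Si](C)(C)C(C)(C)C)[C@H]1CC(=O)O[C@@H]1[C@@H](O)C(C)=O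
F4 | step 11 | MOM ether ketone (γ-lactone on O6; C5–OMOM; C4 ketone) | CC(C)=CCC[C@@H](C)[C@@H](OC(=O)C(C)C)[C@H](O[Si](C)(C)C(C)(C)C)[C@H]1CC(=O)O[C@@H]1[C@@H](OCOC)C(C)=O
F5 | step 18 | phosphonate ester (O5 2-(diphenoxyphosphoryl)propanoate of 26; both epimers at the phosphonate α-carbon) | CN(C)C[C@@H]1C(=O)O[C@H]2[C@H]1[C@@H](O[Si](C)(C)C(C)(C)C)[C@H](OC(=O)C(C)C)[C@H](C)CCC(=O)[C@](C)(O)[C@@H]2OC(=O)C(C)P(=O)(Oc1ccccc1)Oc1ccccc1
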